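**Strategy.** The route rests on the bond between C8 of the right-hand 5,7-dimethoxycoumarin and the cyclohexene CH. This CH is allylic to the ring C=C whose far end carries the methyl group, so it is one terminus of a cyclohexenyl cation, while C8 is the most nucleophilic, least hindered carbon of a phloroglucinol-type ring. A Lewis-acid Friedel–Crafts allylation therefore joins an allylic pivalate already carrying the left coumarin to plain 5,7-dimethoxycoumarin, puts the double bond in place and sets the benzylic stereocentre trans to the quaternary methyl group. The styryl link is carried as a slim alkyne, made from an asymmetric Diels–Alder adduct, and reduced to the E-alkene last.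

Key step: step 6

Remark: compounds 6–8 are drawn as the endo adduct (CHO cis to OPiv); the carbinol configuration is erased at the cation stage of step 6, so its epimer serves equally.
Remark: the catalyst enantiomer in step 3 is the one expected from the usual binding model for 2-substituted acroleins; if the first run shows the opposite sense, the mirror-image catalyst is used with no other change.

**Step 1**
Reactants: 1 5,7-dimethoxycoumarin
Product: 2 8-iodo-5,7-dimethoxycoumarin
Conditions: NIS (1.05 equiv), TFA (cat.), MeCN, 0 °C → rt
Reagents that add atoms: N-iodosuccinimide, O=C1CCC(=O)N1I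
Why: Electrophilic aromatic iodination should go to C8, which is para to the 5-OMe and ortho to the 7-OMe, whereas C6 is crowded by the 5-OMe methyl group that the peri C4–H forces toward it (the pattern known for 5,7-dimethoxybenzopyranones).

**Step 2**
Reactants: 3 3-methylbut-2-enal
Product: 4 (E)-3-methylbuta-1,3-dien-1-yl pivalate
Conditions: t-BuOK, THF, −78 °C; then PivCl, −78 → 0 °C
Reagents that add atoms: pivaloyl chloride, CC(C)(C)C(=O)Cl
Why: γ-Deprotonation of the s-trans enal gives the potassium dienolate, whose O-acylation by the hard acyl chloride should give the (E)-dienyl ester (dienolate O-acylation).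

**Step 3**
Reactants: 4 (E)-3-methylbuta-1,3-dien-1-yl pivalate; 5 methacrolein
Product: 6 (1R,6S)-6-formyl-3,6-dimethylcyclohex-2-en-1-yl pivalate
Conditions: (S)-o-tolyl-CBS-oxazaborolidine·HNTf2 (10–20 mol %), CH2Cl2, −78 → −40 °C
Reagents that add atoms: none
Why: Catalytic asymmetric Diels–Alder reaction in which the 1-acyloxy and 3-methyl groups both send the unsubstituted diene terminus to the β-carbon of methacrolein ("ortho/para" rule) and the chiral oxazaborolidinium ion, holding the s-trans enal by B–O and formyl C–H···O contacts, shields one face of the dienophile so that the quaternary centre should form as (S); this is the only step that sets the absolute configuration.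

**Step 4**
Reactants: 6 (1R,6S)-6-formyl-3,6-dimethylcyclohex-2-en-1-yl pivalate
Product: 7 (1R,6R)-6-ethynyl-3,6-dimethylcyclohex-2-en-1-yl pivalate
Conditions: Bestmann–Ohira reagent, K2CO3, MeOH, 0 °C → rt
Reagents that add atoms: dimethyl (1-diazo-2-oxopropyl)phosphonate, CC(=O)C(=[N+]=[N-])P(=O)(OC)OC
Why: Ohira–Bestmann (Seyferth–Gilbert) homologation of a non-enolisable aldehyde should proceed while the hindered pivalate resists methanolysis, and the quaternary centre cannot epimerise.

**Step 5**
Reactants: 7 (1R,6R)-6-ethynyl-3,6-dimethylcyclohex-2-en-1-yl pivalate; 2 8-iodo-5,7-dimethoxycoumarin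
Product: 8 (1R,6R)-6-[(5,7-dimethoxy-2-oxo-2H-chromen-8-yl)ethynyl]-3,6-dimethylcyclohex-2-en-1-yl pivalate
Conditions: Pd(PPh3)2Cl2 (5 mol %), CuI (10 mol %), i-Pr2NH, THF, rt
Reagents that add atoms: none
Why: Sonogashira coupling of an aryl iodide with a terminal alkyne runs at room temperature, where the hindered trisubstituted allylic pivalate should not be ionised by Pd(0).

**Step 6**
Reactants: 8 (1R,6R)-6-[(5,7-dimethoxy-2-oxo-2H-chromen-8-yl)ethynyl]-3,6-dimethylcyclohex-2-en-1-yl pivalate; 1 5,7-dimethoxycoumarin
Product: 10 8-{[(1S,2R)-2-(5,7-dimethoxy-2-oxo-2H-chromen-8-yl)-1,4-dimethylcyclohex-3-en-1-yl]ethynyl}-5,7-dimethoxycoumarin, via allyl cation 9 (not isolated)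
Conditions: Sc(OTf)3 (10 mol %), 1 (3 equiv), MeNO2–CH2Cl2, −20 °C → rt
Reagents that add atoms: none
Why: Sc(OTf)3 ionises the secondary allylic pivalate to the cyclohexenyl cation 9, whose charge is shared by the methyl-bearing ring carbon and the carbon next to the quaternary centre, and C8 of 1 attacks the latter in an electrophilic aromatic substitution, after which proton loss restores the arene and the catalyst. The closest known reaction type is the Lewis-acid Friedel–Crafts allylation of resorcinol and phloroglucinol ethers with cyclic allylic alcohols or esters, as in cannabidiol-type terpene–arene couplings, which likewise makes an aryl–CH bond flanked by two oxygens next to a substituted ring carbon and leaves the methyl-substituted double bond. No ring is closed. The new stereocentre is controlled by the adjacent quaternary carbon: the arene should enter anti to its methyl group, the larger substituent, and syn to the rod-like alkynyl group, and this isomer (methyl equatorial, alkynyl axial) is also the more stable one if the alkylation is reversible. The step needs attack at the secondary rather than the tertiary allyl terminus (the latter would give a strained quaternary benzylic carbon), reaction at C8 rather than C6 of 1 (same electronic and steric bias as in step 1), and capture by 1 rather than by the coumarin ring of 8 (whose only free position is the hindered C6, and 1 is in excess). Both epimers of 8 give the same cation, so the configuration of the leaving group does not matter.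

**Step 7**
Reactants: 10 8-{[(1S,2R)-2-(5,7-dimethoxy-2-oxo-2H-chromen-8-yl)-1,4-dimethylcyclohex-3-en-1-yl]ethynyl}-5,7-dimethoxycoumarin
Product: 12 8-[(E)-2-[(1R,2R)-2-(5,7-dimethoxy-2-oxo-2H-chromen-8-yl)-1,4-dimethylcyclohex-3-en-1-yl]ethenyl]-5,7-dimethoxycoumarin (target), via (Z)-vinylsilane 11 (not isolated)
Conditions: [Cp*Ru(MeCN)3]PF6 (5 mol %), (EtO)3SiH, CH2Cl2, 0 °C → rt; volatiles removed; then CuI (20 mol %), TBAF·3H2O, THF, rt
Reagents that add atoms: none
Why: Cationic Cp*Ru-catalysed trans-hydrosilylation of the internal alkyne, then copper/fluoride protodesilylation with retention, is a net trans-reduction to the E-alkene; either regioisomer of 11 gives the same product, and the ring and coumarin C=C bonds, the lactones and both stereocentres should be untouched.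

**Compound list**
1 | 5,7-dimethoxycoumarin (5,7-dimethoxy-2H-chromen-2-one) | COc1cc(OC)c2ccc(=O)oc2c1 | starting material
2 | 8-iodo-5,7-dimethoxycoumarin | COc1cc(OC)c2ccc(=O)oc2c1I | intermediate
3 | 3-methylbut-2-enal | CC(C)=CC=O | starting material
4 | (E)-3-methylbuta-1,3-dien-1-yl pivalate | CC(=C)/C=C/OC(=O)C(C)(C)C | intermediate
5 | methacrolein (2-methylprop-2-enal) | CC(=C)C=O | starting material
6 | (1R,6S)-6-formyl-3,6-dimethylcyclohex-2-en-1-yl pivalate | O=C[C@@]1(C)CCC(C)=C[C@H]1OC(=O)C(C)(C)C | intermediate
7 | (1R,6R)-6-ethynyl-3,6-dimethylcyclohex-2-en-1-yl pivalate | C#C[C@@]1(C)CCC(C)=C[C@H]1OC(=O)C(C)(C)C | intermediate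
8 | (1R,6R)-6-[(5,7-dimethoxy-2-oxo-2H-chromen-8-yl)ethynyl]-3,6-dimethylcyclohex-2-en-1-yl pivalate | COc1cc(OC)c2ccc(=O)oc2c1C#C[C@@]1(C)CCC(C)=C[C@H]1OC(=O)C(C)(C)C | intermediate
9 | cyclohexenyl (allyl) cation from 8, positive charge shared by the ring CH next to the quaternary carbon and the methyl-bearing ring carbon | COc1cc(OC)c2ccc(=O)oc2c1C#C[C@@]1(C)CCC(C)=C[CH+]1 | intermediate
10 | 8-{[(1S,2R)-2-(5,7-dimethoxy-2-oxo-2H-chromen-8-yl)-1,4-dimethylcyclohex-3-en-1-yl]ethynyl}-5,7-dimethoxycoumarin | COc1cc(OC)c2ccc(=O)oc2c1C#C[C@@]1(C)CCC(C)=C[C@H]1c1c(OC)cc(OC)c2ccc(=O)oc12 | intermediate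
11 | (Z)-vinylsilane from 10, triethoxysilyl drawn on the alkene carbon bound to the coumarin ring, H on the other alkene carbon trans to silicon (the regioisomer converges) | COc1cc(OC)c2ccc(=O)oc2c1/C([Si](OCC)(OCC)OCC)=C/[C@@]1(C)CCC(C)=C[C@H]1c1c(OC)cc(OC)c2ccc(=O)oc12 | intermediate
12 | 8-[(E)-2-[(1R,2R)-2-(5,7-dimethoxy-2-oxo-2H-chromen-8-yl)-1,4-dimethylcyclohex-3-en-1-yl]ethenyl]-5,7-dimethoxycoumarin | COc1cc(OC)c2ccc(=O)oc2c1/C=C/[C@@]1(C)CCC(C)=C[C@H]1c1c(OC)cc(OC)c2ccc(=O)oc12 | target

**Step count.** Total: 7 steps. Longest linear sequence: 6 steps (3 → 4 → 6 → 7 → 8 → 10 → 12).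

**Steps most likely to fail**

1. Step 6. The arene may add to the allyl cation on the face cis to the methyl group, at the tertiary terminus, or through C6 of the coumarin, and the cation may be lost by elimination to dienes or by alkylating the coumarin ring of another molecule of 8. The fallback sets out from 8 and 2 and comes back to the route at 10. A nickel-catalysed reductive cross-electrophile coupling (NiCl2·glyme, a bipyridine ligand, Mn, DMA) joins the aryl iodide to the allylic pivalate through an allylnickel species. The C–I bond fixes C8, the aryl group should be delivered to the secondary allyl terminus on the face away from the methyl group, and no free cation is involved. This fallback makes no new compound (F0).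

2. Step 7. The ruthenium catalyst may fail to engage an alkyne that is shielded on one side by the quaternary carbon and on the other by the 2,6-disubstituted aryl ring, and fluoride may open a lactone during protodesilylation. The fallback sets out from 10 and comes back at 12. Cis-semihydrogenation (Lindlar catalyst, quinoline, H2) should give the (Z)-alkene F1. Z→E isomerisation with catalytic iodine under visible light, driven by relief of the strain between the quaternary carbon and the aryl ring, then gives 12.

3. Step 3. The catalyst may discriminate the faces of methacrolein poorly with an acyloxydiene it has not been paired with before, the ester carbonyl may compete for the Lewis acid, and the diene or the allylic ester product may ionise under the strong acid. The fallback sets out from 3 and comes back at 10, with auxiliary control replacing catalyst control. The potassium dienolate of 3 is acylated with (S)-O-methylmandeloyl chloride to the (E)-dienyl (S)-2-methoxy-2-phenylacetate F2. Its Diels–Alder reaction with 5 (BF3·OEt2, CH2Cl2, −78 °C) gives diastereomers, from which the (1R,6S)-aldehyde F3 is separated by chromatography or crystallisation. Ohira–Bestmann homologation gives the alkyne F4, and Sonogashira coupling with 2 gives the aryl alkyne F5. Under the conditions of step 6, F5 is ionised with loss of the auxiliary acid and coupled with 1 to give 10.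

**Further compounds**
F0 | step 6 | none | none
F1 | step 7 | 8-[(Z)-2-[(1R,2R)-2-(5,7-dimethoxy-2-oxo-2H-chromen-8-yl)-1,4-dimethylcyclohex-3-en-1-yl]ethenyl]-5,7-dimethoxycoumarin | COc1cc(OC)c2ccc(=O)oc2c1/C=C\[C@@]1(C)CCC(C)=C[C@H]1c1c(OC)cc(OC)c2ccc(=O)oc12
F2 | step 3 | (E)-3-methylbuta-1,3-dien-1-yl (S)-2-methoxy-2-phenylacetate | CO[C@H](C(=O)O/C=C/C(C)=C)c1ccccc1
F3 | step 3 | (1R,6S)-6-formyl-3,6-dimethylcyclohex-2-en-1-yl (S)-2-methoxy-2-phenylacetate | O=C[C@@]1(C)CCC(C)=C[C@H]1OC(=O)[C@@H](OC)c1ccccc1
F4 | step 3 | (1R,6R)-6-ethynyl-3,6-dimethylcyclohex-2-en-1-yl (S)-2-methoxy-2-phenylacetate | C#C[C@@]1(C)CCC(C)=C[C@H]1OC(=O)[C@@H](OC)c1ccccc1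
F5 | step 3 | (1R,6R)-6-[(5,7-dimethoxy-2-oxo-2H-chromen-8-yl)ethynyl]-3,6-dimethylcyclohex-2-en-1-yl (S)-2-methoxy-2-phenylacetate | COc1cc(OC)c2ccc(=O)oc2c1C#C[C@@]1(C)CCC(C)=C[C@H]1OC(=O)[C@@H](OC)c1ccccc1
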